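**Numbering.** Unit 1 is the 7-methoxyflavone (atoms unprimed, ring B primed). Unit 2 is the flavone joined through C8'' (ring A and ring C double-primed, ring B triple-primed). Ar1 stands for the 5-(benzyloxy)-2-[4-(benzyloxy)phenyl]-7-methoxy-4-oxo-4H-chromen-6-yl group.

## Analysis of the target

The target 32 is a biflavone: two 5,7,4'-trioxygenated 2-aryl-4H-chromen-4-one units joined by one bond between C6 of unit 1 and C8'' of unit 2. Unit 1 carries the only methyl ether (O7); the other five oxygens are free phenols. There is no stereogenic carbon, and the C6–C8'' axis, flanked by four oxygen-bearing ortho carbons (C5, C7, C7'', C8a''), has no descriptor, so nothing has to be set or correlated. The sensitive parts are the two pyranone rings (opened by hot alkali, attacked by hard nucleophiles, reducible at C2=C3) and the electron-rich polyphenol, which oxidises in basic air. Keeping one O-methyl apart from five hydroxyls rules out late methylation or demethylation, so the other oxygens must travel as ethers that come off under neutral conditions. The hard problem is the biaryl bond: it links two electron-rich rings, is tetra-ortho-substituted, and must sit at C6 in one unit but at C8'' in the other, although these positions respond alike to electrophiles. The strategy rests on ring A of unit 2, whose oxygens alternate (C5'', C7'', C8a'') and whose C8a'' oxygen lies between the aryl-bearing C8'' and C4a''. A 4-aryl-3-siloxycyclobutenone and a siloxyalkyne assemble exactly this arene, with the aryl–C8'' bond already present as an sp3–sp2 bond and with C8a''–OH, the future O1'', as the only free phenol.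

## Retrosynthetic reasoning

**Protecting groups (32 ⇐ 31 ⇐ 30).** The three O–benzyl bonds (O5, O4', O4''') of 31 are cut by hydrogenolysis and the two O–silyl bonds (O5'', O7'') of 30 by desilylation. Both removals are neutral and leave the 7-O-methyl group and the pyranone rings alone, so the methyl ether can be present from compound 1 onward.

**Ring C of unit 2 (30 ⇐ 28 ⇐ 27 ⇐ 24 + 25).** Cutting O1''–C2'' gives the o-hydroxyaryl ynone 28. This comes from alcohol 27 by oxidation, and 27 from a C3''–C4'' cut into aldehyde 24 and alkyne 25, used as acetylide 26. Ring B of unit 2 and C2''/C3'' thus enter as one intact piece, and the arene only has to supply one carbon at C4a''. The forward closure must be 6-endo at C2''.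

**C4'' (24 ⇐ 22).** The C4a''–C4'' bond is cut. Phenol 22 has a single free hydroxyl (on C8a'') with exactly one unsubstituted ortho carbon, C4a''. A phenoxide-directed formylation therefore has one site only; C6'' is para to that hydroxyl and is not addressed.

**Ring A of unit 2 (22 ⇐ 17 + 14), the key disconnection.** C4a''–C8a'' and C5''–C6'' are cut. This removes C4a'' and C5'' with its oxygen as siloxyalkyne 14 and leaves C8a''–C8''–C7''–C6'' as cyclobutenone 17. The cut is made here, and not at the biaryl bond, because it replaces a coupling of two hindered, electron-rich arenes by a pericyclic ring construction. The forward reaction has to insert 14 between C8a'' and C6'' with the CH terminus on C8a'', re-form C8''–C8a'' in a six-electron closure, and leave only the C8a'' oxygen unprotected.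

**The cyclobutenone (17 ⇐ 16 ⇐ 15 ⇐ 9 + 14).** 17 is cut at C7''–C8'' and at C6''–C8a''; the latter bond is sacrificial and is broken again in the key step. The pieces are arylketene 16 and a second molecule of 14. Ketene 16 is reached from acid 9 through chloride 15. The polarisation of 14 that sets the oxygen pattern in the key step also puts the siloxy carbon next to C8'' here.

**The future biaryl bond (9 ⇐ 8 ⇐ 6 + 7).** C6–C8'' is cut between the arene of unit 1 and a methylene, giving aryl iodide 6 and zinc enolate 7. The bond that ends up tetra-ortho-substituted is thus made while C8'' is an unhindered primary sp3 carbon. Ester 8 is then only hydrolysed to 9.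

**C6 functionalisation (6 ⇐ 5 ⇐ 4).** The O5–benzyl and C6–I bonds are cut in this order. The free, chelated 5-hydroxyl of 4 is needed to steer iodination to C6; once O5 is alkylated the attack would go to C8.

**Ring C of unit 1 (4 ⇐ 3 ⇐ 1 + 2).** O1–C2 is cut to diketone 3, and C2–C3 to acetophenone 1 and aroyl chloride 2. Compound 1 already holds the methyl ether and has two equivalent phenols, so the ring closure has no regiochemical choice.

**The siloxyalkyne (14 ⇐ 13 ⇐ 10).** The terminal C–H of 14 is traced to a C–Si bond in 13. The C–O bond of 13 is traced to oxygenation of acetylide 11, made from 10, followed by O-silylation of ynolate 12.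

## Alternatives that were turned down

**Alternative 1:** Ring A of unit 1 is cut at C4a–C5. The product of the key step is chalcone A1, and its precursor is the 3-aryl-4-hydroxy-2-pyrone A2, whose lactone masks a linear polyketone. In the forward step a magnesium alkoxide in an alcohol would open the lactone of A2, and the C4a methylene, flanked by two ketones, would close onto the released ester carbon C5 in a Claisen condensation.
- For: the step is biomimetic and ionic under mild conditions, and the aryl–C6 bond is made on a pyrone, which is less hindered than an arene–arene coupling.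
- Against: in A1 the hydroxyls on C5 and C8a are both free and both ortho to the acyl group. Closure of ring C through the wrong one gives the 8,8''-linked skeleton, so the key step leaves the position of the linkage open. O7 then has to be methylated after the fact. The open chain freed from A2 can also fold by other aldol modes or add to its own enone.
- Comparison: it matches the chosen route in avoiding a tetra-ortho arene–arene coupling and is gentler, since it involves no ketene. The chosen route offers in exchange a linkage position and an oxygen differentiation that are fixed by the connectivity of 17 and 14.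

**Alternative 2:** Both pyranones are cut at C2=C3 and C2''=C3''. The precursor is the bis(acylphosphorane) bis(aroate) A4; on heating, each ylide carbon would attack the neighbouring aryl ester carbonyl to give A3 with loss of the phosphine oxide.
- For: two rings are closed in one neutral thermal step by a well-behaved intramolecular Wittig reaction. In late-stage step economy this is stronger than the chosen route.
- Against: A4 already contains the C6–C8'' biaryl, with six differentiated oxygens and two acyl groups. The unsymmetrical, tetra-ortho-substituted arene–arene coupling and a long protecting-group sequence therefore have to be solved first. A3 also still needs a selective demethylation at O5 beside the O7 methyl ether.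
- Comparison: the chosen route gives up the double closure. In its place it makes the hindered bond as an sp3–sp2 bond and obtains the one free phenol it needs directly from the key step.

**Alternative 3:** Ring A of unit 1 is cut at C7–C8 and C5–C6, leading to pyranone ester A6 and arylacetyl chloride A7. With a lithium amide base the methyl carbanion (C8) of A6 would be acylated by A7, and the C6 enolate would then close on the ester carbon C5 to give A5.
- For: it shares the sp3–sp2 logic for the hindered bond and fixes the linkage by construction. The C8 functionalisation of a 5,7-dialkoxyflavone needed for A7 follows the intrinsic preference of electrophiles; on this point it is stronger than the chosen route, which must steer iodination to C6.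
- Against: A7 has acidic benzylic hydrogens next to the acyl chloride, so the base would convert it to a ketene in competition with C-acylation, and O-acylation or double acylation of A6 can occur. The closing Claisen step needs enolisation at a carbon bearing a di-ortho-substituted aryl group and attack on an ester deactivated by the ring oxygen. A5 has two free phenols and still needs a selective methylation at O7.
- Comparison: the chosen route builds its ring without strong base next to a chromone and ends with one free phenol in the right place.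

Key step: step 9

Remark: 32 has no stereocentre and its structure gives no descriptor for the C6–C8'' axis; the axis is treated as unspecified and is formed without control.
Remark: (triisopropylsilyloxy)ethyne 14 is not assumed to be purchasable and is prepared in steps 6 and 7.

## Route

Step 1
Reactants: 1 2',6'-dihydroxy-4'-methoxyacetophenone; 2 4-(benzyloxy)benzoyl chloride
Product: 4 2-[4-(benzyloxy)phenyl]-5-hydroxy-7-methoxy-4H-chromen-4-one, via diketone 3 (not isolated)
Conditions: LiN(SiMe3)2 (4.2 equiv), THF, −78 → −10 °C; 2, −78 °C → rt; aq. HCl; crude 3, p-TsOH·H2O (cat.), toluene, 90 °C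
Reagents that add atoms: none
Why: Baker–Venkataraman-type flavone synthesis run as a direct C-acylation: the polylithiated acetophenone (two phenoxides and the ketone enolate) should be acylated on carbon by 2, and acid-catalysed cyclodehydration of 3 through either of its two equivalent phenols should give the 5-hydroxy-7-methoxyflavone; catalytic sulfonic acid in warm toluene spares the aryl benzyl ether.

Step 2
Reactants: 4 2-[4-(benzyloxy)phenyl]-5-hydroxy-7-methoxy-4H-chromen-4-one
Product: 5 2-[4-(benzyloxy)phenyl]-5-hydroxy-6-iodo-7-methoxy-4H-chromen-4-one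
Conditions: BnMe3N+ ICl2− (1.1 equiv), CaCO3, CH2Cl2/MeOH, rt
Reagents that add atoms: benzyltrimethylammonium dichloroiodate, SMILES C[N+](C)(C)Cc1ccccc1.Cl[I-]Cl
Why: Electrophilic aromatic iodination steered by the free, chelated 5-hydroxyl to its ortho carbon C6, with CaCO3 taking up the HCl; it is placed before O5-alkylation because 5-O-alkylated 5,7-dioxygenated flavones are attacked at C8.

Step 3
Reactants: 5 2-[4-(benzyloxy)phenyl]-5-hydroxy-6-iodo-7-methoxy-4H-chromen-4-one
Product: 6 5-(benzyloxy)-2-[4-(benzyloxy)phenyl]-6-iodo-7-methoxy-4H-chromen-4-one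
Conditions: BnBr, K2CO3, Bu4NI (cat.), DMF, 60 °C
Reagents that add atoms: benzyl bromide, SMILES BrCc1ccccc1
Why: Williamson etherification; the hydrogen-bonded, iodine-flanked 5-hydroxyl is sluggish and needs warm DMF with iodide catalysis, but 5 holds no competing nucleophile.

Step 4
Reactants: 6 5-(benzyloxy)-2-[4-(benzyloxy)phenyl]-6-iodo-7-methoxy-4H-chromen-4-one; 7 (2-ethoxy-2-oxoethyl)zinc bromide
Product: 8 ethyl 2-(Ar1)acetate
Conditions: Pd2(dba)3 (2.5 mol%), XPhos (10 mol%), THF, 60 °C
Reagents that add atoms: none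
Why: Negishi coupling of a Reformatsky reagent (palladium-catalysed α-arylation of a zinc ester enolate): oxidative addition of zerovalent palladium into C6–I, transmetalation and reductive elimination form the C6–CH2 bond; the bulky biarylphosphine is chosen for the di-ortho-substituted iodide, and the weakly basic zinc enolate leaves the chromone untouched.

Step 5
Reactants: 8 ethyl 2-(Ar1)acetate
Product: 9 2-(Ar1)acetic acid
Conditions: LiOH·H2O (2 equiv), THF/H2O, rt; 1 M HCl to pH 3, 0 °C
Reagents that add atoms: lithium hydroxide monohydrate, SMILES [Li+].[OH-].O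
Why: Ester saponification at room temperature; the donor-substituted flavone should not be opened by dilute hydroxide in the cold, and the brief, dilute acidification spares the benzyl ethers.

Step 6
Reactants: 10 trimethylsilylacetylene
Product: 13 triisopropyl{[(trimethylsilyl)ethynyl]oxy}silane, via lithium acetylide 11 (not isolated), via lithium ynolate 12 (not isolated)
Conditions: n-BuLi, THF, −78 °C; LiOOt-Bu (from t-BuOOH and LiN(SiMe3)2, THF, −78 °C), −78 → 0 °C; i-Pr3SiOTf, −78 → 0 °C
Reagents that add atoms: tert-butyl hydroperoxide, SMILES CC(C)(C)OO; triisopropylsilyl trifluoromethanesulfonate, SMILES CC(C)[Si](OS(=O)(=O)C(F)(F)F)(C(C)C)C(C)C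
Why: Electrophilic oxygenation of a lithium acetylide by lithium tert-butyl peroxide gives ynolate 12; the bulky silyl triflate should go to oxygen because the carbon terminus already carries Me3Si, and 13 is kept cold to avoid a 1,3-silyl shift to a bis(silyl)ketene.

Step 7
Reactants: 13 triisopropyl{[(trimethylsilyl)ethynyl]oxy}silane
Product: 14 (triisopropylsilyloxy)ethyne
Conditions: K2CO3 (0.2 equiv), MeOH, 0 °C; pentane extraction
Reagents that add atoms: none
Why: Protodesilylation of an alkynyl–SiMe3 bond by catalytic methoxide; the hindered O–Si(i-Pr)3 bond and the ynol ether itself, which needs acid to add methanol, should survive short basic methanolysis at 0 °C.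

Step 8
Reactants: 9 2-(Ar1)acetic acid; 14 (triisopropylsilyloxy)ethyne
Product: 17 racemic 4-(Ar1)-3-(triisopropylsilyloxy)cyclobut-2-en-1-one, via acid chloride 15 (not isolated), via arylketene 16 (not isolated)
Conditions: Me2C=C(Cl)NMe2 (1.2 equiv), CH2Cl2, 0 °C → rt; added over 2 h to 14 (2.0 equiv), Et3N (1.5 equiv), CH2Cl2, rt; short silica plug
Reagents that add atoms: none
Why: Neutral acid chloride formation with an α-chloroenamine (no HCl, pyranone carbonyl untouched), dehydrochlorination to ketene 16 and ketene–ynol ether [2+2] cycloaddition, in which the nucleophilic CH terminus of 14 bonds to the ketene carbonyl carbon so that the siloxy carbon ends up next to CH(Ar1); slow addition keeps 16 dilute against dimerisation, and the C4 stereocentre forms racemic and is erased in step 9.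

Step 9
Reactants: 17 racemic 4-(Ar1)-3-(triisopropylsilyloxy)cyclobut-2-en-1-one; 14 (triisopropylsilyloxy)ethyne
Product: 22 5-(benzyloxy)-2-[4-(benzyloxy)phenyl]-6-[2-hydroxy-4,6-bis(triisopropylsilyloxy)phenyl]-7-methoxy-4H-chromen-4-one, via vinylketene 18 (not isolated), via vinylcyclobutenone 19 (not isolated), via dienylketene 20 (not isolated), via cyclohexadienone 21 (not isolated)
Conditions: 14 (3 equiv), toluene, degassed, sealed tube, 80 → 110 °C
Reagents that add atoms: none
Why: Danheiser benzannulation of a cyclobutenone with a siloxyalkyne, the known route to resorcinol derivatives: a thermal conrotatory four-electron opening of 17 breaks C8''–C8a'' and gives vinylketene 18, which adds 14 across its ketene C=C in a [2+2] step (C8a''–C4a'' and C6''–C5'' formed) to give 19. A second four-electron opening of 19 breaks the sacrificial C8a''–C6'' bond, and the dienylketene 20 closes ring A of unit 2 by a thermal disrotatory six-electron electrocyclisation that re-forms C8''–C8a''; dienone 21 then tautomerises to the phenol. The step needs one regioselectivity: the CH terminus of 14 must bond to the ketene carbonyl carbon, which the oxygen donor on the other alkyne carbon secures, so the three ring oxygens alternate and the free hydroxyl lands on C8a''. Only the dienylketene with C8a'' and C7'' cis across the central double bond can close; both ring openings are reversible, so the other isomer returns and is funnelled through. The usual escape of 4-arylcyclobutenones, closure onto an aryl ortho carbon to a naphthol, has no hydrogen to lose because C5 and C7 both carry oxygen. The stereocentres of 17, 19 and 21 disappear on aromatisation, and no stereocentre is created.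

Step 10
Reactants: 22 5-(benzyloxy)-2-[4-(benzyloxy)phenyl]-6-[2-hydroxy-4,6-bis(triisopropylsilyloxy)phenyl]-7-methoxy-4H-chromen-4-one
Product: 24 3-(Ar1)-2-hydroxy-4,6-bis(triisopropylsilyloxy)benzaldehyde, via salicyl alcohol 23 (not isolated)
Conditions: MgCl2 (3 equiv), Et3N (6 equiv), (CH2O)n (10 equiv), THF, reflux; 1 M HCl, 0 °C
Reagents that add atoms: paraformaldehyde (formaldehyde unit), SMILES C=O
Why: Magnesium-mediated ortho-formylation (Casnati–Skattebøl type): the magnesium phenoxide of the only free phenol binds formaldehyde and delivers it to the single free ortho carbon C4a''; alcohol 23 is oxidised in the flask by Oppenauer-type hydride transfer to a second formaldehyde, and C6'', para to the phenol, is not reached.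

Step 11
Reactants: 24 3-(Ar1)-2-hydroxy-4,6-bis(triisopropylsilyloxy)benzaldehyde; 25 1-(benzyloxy)-4-ethynylbenzene
Product: 27 5-(benzyloxy)-2-[4-(benzyloxy)phenyl]-6-{3-[3-(4-benzyloxyphenyl)-1-hydroxyprop-2-yn-1-yl]-2-hydroxy-4,6-bis(triisopropylsilyloxy)phenyl}-7-methoxy-4H-chromen-4-one, via lithium acetylide 26 (not isolated)
Conditions: 25, n-BuLi, THF, −78 °C; added to 24 pretreated with LiN(SiMe3)2 (1.05 equiv), THF, −78 → −40 °C; aq. NH4Cl
Reagents that add atoms: none
Why: 1,2-Addition of a lithium acetylide to an aldehyde; the phenol is deprotonated first so that 26 is not consumed as a base, and at low temperature the aldehyde reacts far faster than the vinylogous ester carbonyl of unit 1. The carbinol centre forms without control and is removed in step 12.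

Step 12
Reactants: 27 propargylic alcohol from step 11
Product: 28 5-(benzyloxy)-2-[4-(benzyloxy)phenyl]-6-{3-[3-(4-benzyloxyphenyl)prop-2-ynoyl]-2-hydroxy-4,6-bis(triisopropylsilyloxy)phenyl}-7-methoxy-4H-chromen-4-one
Conditions: MnO2 (activated, excess), CH2Cl2, rt
Reagents that add atoms: none
Why: MnO2 oxidation of a benzylic, propargylic alcohol to the ynone; phenol, silyl ethers and benzyl ethers are inert to it.

Step 13
Reactants: 28 ynone from step 12
Product: 30 5,4',4'''-tri-O-benzyl-7-O-methyl-5'',7''-bis-O-(triisopropylsilyl)-6,8''-biapigenin, via enaminone 29 (not isolated)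
Conditions: Et2NH (5 equiv), EtOH/THF, rt → 60 °C
Reagents that add atoms: none
Why: Amine-promoted cyclisation of an o-hydroxyaryl ynone: conjugate addition of Et2NH gives enaminone 29, and the C8a'' hydroxyl then adds to the same carbon (C2'') and expels the amine, a net 6-endo closure; the 5-exo path to an aurone would need attack at C3'' and is not open from 29.

Step 14
Reactants: 30 silylated biflavone from step 13
Product: 31 5,4',4'''-tri-O-benzyl-7-O-methyl-6,8''-biapigenin
Conditions: Bu4NF (2.5 equiv), AcOH (2.5 equiv), THF, 0 °C → rt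
Reagents that add atoms: none
Why: Fluoride cleavage of two aryl silyl ethers; acetic acid buffers the phenoxides against air oxidation, and benzyl ethers and both flavone rings are untouched.

Step 15
Reactants: 31 5,4',4'''-tri-O-benzyl-7-O-methyl-6,8''-biapigenin
Product: 32 7-O-methyl-6,8''-biapigenin (target CNP0246647.0)
Conditions: H2 (1 atm), 10% Pd/C, THF/MeOH, rt
Reagents that add atoms: none
Why: Hydrogenolysis of three aryl benzyl ethers over palladium on carbon; the C2=C3 bonds are part of vinylogous esters and are reduced much more slowly, so the reaction is stopped once debenzylation is complete.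

## Compound list

1 | 2',6'-dihydroxy-4'-methoxyacetophenone | COc1cc(O)c(C(C)=O)c(O)c1 | starting material
2 | 4-(benzyloxy)benzoyl chloride | O=C(Cl)c1ccc(OCc2ccccc2)cc1 | starting material
3 | 1-[4-(benzyloxy)phenyl]-3-(2,6-dihydroxy-4-methoxyphenyl)propane-1,3-dione | COc1cc(O)c(C(=O)CC(=O)c2ccc(OCc3ccccc3)cc2)c(O)c1 | intermediate
4 | 2-[4-(benzyloxy)phenyl]-5-hydroxy-7-methoxy-4H-chromen-4-one | COc1cc(O)c2c(=O)cc(-c3ccc(OCc4ccccc4)cc3)oc2c1 | intermediate
5 | 2-[4-(benzyloxy)phenyl]-5-hydroxy-6-iodo-7-methoxy-4H-chromen-4-one | COc1cc2oc(-c3ccc(OCc4ccccc4)cc3)cc(=O)c2c(O)c1I | intermediate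
6 | 5-(benzyloxy)-2-[4-(benzyloxy)phenyl]-6-iodo-7-methoxy-4H-chromen-4-one | COc1cc2oc(-c3ccc(OCc4ccccc4)cc3)cc(=O)c2c(OCc2ccccc2)c1I | intermediate
7 | (2-ethoxy-2-oxoethyl)zinc bromide | CCOC(=O)C[Zn]Br | starting material
8 | ethyl 2-{5-(benzyloxy)-2-[4-(benzyloxy)phenyl]-7-methoxy-4-oxo-4H-chromen-6-yl}acetate | COc1cc2oc(-c3ccc(OCc4ccccc4)cc3)cc(=O)c2c(OCc2ccccc2)c1CC(=O)OCC | intermediate
9 | 2-{5-(benzyloxy)-2-[4-(benzyloxy)phenyl]-7-methoxy-4-oxo-4H-chromen-6-yl}acetic acid | COc1cc2oc(-c3ccc(OCc4ccccc4)cc3)cc(=O)c2c(OCc2ccccc2)c1CC(=O)O | intermediate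
10 | trimethylsilylacetylene | C#C[Si](C)(C)C | starting material
11 | lithium (trimethylsilyl)ethynide | [Li]C#C[Si](C)(C)C | intermediate
12 | lithium 2-(trimethylsilyl)ethynolate | [Li]OC#C[Si](C)(C)C | intermediate
13 | triisopropyl{[(trimethylsilyl)ethynyl]oxy}silane | C[Si](C)(C)C#CO[Si](C(C)C)(C(C)C)C(C)C | intermediate
14 | (triisopropylsilyloxy)ethyne | C#CO[Si](C(C)C)(C(C)C)C(C)C | intermediate
15 | 2-(Ar1)acetyl chloride | COc1cc2oc(-c3ccc(OCc4ccccc4)cc3)cc(=O)c2c(OCc2ccccc2)c1CC(=O)Cl | intermediate
16 | 2-(Ar1)ethen-1-one (arylketene) | COc1cc2oc(-c3ccc(OCc4ccccc4)cc3)cc(=O)c2c(OCc2ccccc2)c1C=C=O | intermediate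
17 | racemic 4-(Ar1)-3-(triisopropylsilyloxy)cyclobut-2-en-1-one | COc1cc2oc(-c3ccc(OCc4ccccc4)cc3)cc(=O)c2c(OCc2ccccc2)c1C1C(=O)C=C1O[Si](C(C)C)(C(C)C)C(C)C | intermediate
18 | (3Z)-4-(Ar1)-3-(triisopropylsilyloxy)buta-1,3-dien-1-one | COc1cc2oc(-c3ccc(OCc4ccccc4)cc3)cc(=O)c2c(OCc2ccccc2)c1/C=C(O[Si](C(C)C)(C(C)C)C(C)C)/C=C=O | intermediate
19 | racemic 4-[(Z)-2-(Ar1)-1-(triisopropylsilyloxy)ethenyl]-3-(triisopropylsilyloxy)cyclobut-2-en-1-one | COc1cc2oc(-c3ccc(OCc4ccccc4)cc3)cc(=O)c2c(OCc2ccccc2)c1/C=C(O[Si](C(C)C)(C(C)C)C(C)C)/C1C(=O)C=C1O[Si](C(C)C)(C(C)C)C(C)C | intermediate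
20 | (3E,5Z)-6-(Ar1)-3,5-bis(triisopropylsilyloxy)hexa-1,3,5-trien-1-one | COc1cc2oc(-c3ccc(OCc4ccccc4)cc3)cc(=O)c2c(OCc2ccccc2)c1/C=C(O[Si](C(C)C)(C(C)C)C(C)C)/C=C(O[Si](C(C)C)(C(C)C)C(C)C)\C=C=O | intermediate
21 | racemic 6-(Ar1)-3,5-bis(triisopropylsilyloxy)cyclohexa-2,4-dien-1-one | COc1cc2oc(-c3ccc(OCc4ccccc4)cc3)cc(=O)c2c(OCc2ccccc2)c1C1C(=O)C=C(O[Si](C(C)C)(C(C)C)C(C)C)C=C1O[Si](C(C)C)(C(C)C)C(C)C | intermediate
22 | 5-(benzyloxy)-2-[4-(benzyloxy)phenyl]-6-[2-hydroxy-4,6-bis(triisopropylsilyloxy)phenyl]-7-methoxy-4H-chromen-4-one | COc1cc2oc(-c3ccc(OCc4ccccc4)cc3)cc(=O)c2c(OCc2ccccc2)c1-c1c(O)cc(O[Si](C(C)C)(C(C)C)C(C)C)cc1O[Si](C(C)C)(C(C)C)C(C)C | intermediate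
23 | 5-(benzyloxy)-2-[4-(benzyloxy)phenyl]-6-[2-hydroxy-3-(hydroxymethyl)-4,6-bis(triisopropylsilyloxy)phenyl]-7-methoxy-4H-chromen-4-one | COc1cc2oc(-c3ccc(OCc4ccccc4)cc3)cc(=O)c2c(OCc2ccccc2)c1-c1c(O)c(CO)c(O[Si](C(C)C)(C(C)C)C(C)C)cc1O[Si](C(C)C)(C(C)C)C(C)C | intermediate
24 | 3-(Ar1)-2-hydroxy-4,6-bis(triisopropylsilyloxy)benzaldehyde | COc1cc2oc(-c3ccc(OCc4ccccc4)cc3)cc(=O)c2c(OCc2ccccc2)c1-c1c(O)c(C=O)c(O[Si](C(C)C)(C(C)C)C(C)C)cc1O[Si](C(C)C)(C(C)C)C(C)C | intermediate
25 | 1-(benzyloxy)-4-ethynylbenzene | C#Cc1ccc(OCc2ccccc2)cc1 | starting material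
26 | lithium [4-(benzyloxy)phenyl]ethynide | [Li]C#Cc1ccc(OCc2ccccc2)cc1 | intermediate
27 | 5-(benzyloxy)-2-[4-(benzyloxy)phenyl]-6-{3-[3-(4-benzyloxyphenyl)-1-hydroxyprop-2-yn-1-yl]-2-hydroxy-4,6-bis(triisopropylsilyloxy)phenyl}-7-methoxy-4H-chromen-4-one (carbinol centre uncontrolled) | COc1cc2oc(-c3ccc(OCc4ccccc4)cc3)cc(=O)c2c(OCc2ccccc2)c1-c1c(O)c(C(O)C#Cc2ccc(OCc3ccccc3)cc2)c(O[Si](C(C)C)(C(C)C)C(C)C)cc1O[Si](C(C)C)(C(C)C)C(C)C | intermediate
28 | 5-(benzyloxy)-2-[4-(benzyloxy)phenyl]-6-{3-[3-(4-benzyloxyphenyl)prop-2-ynoyl]-2-hydroxy-4,6-bis(triisopropylsilyloxy)phenyl}-7-methoxy-4H-chromen-4-one | COc1cc2oc(-c3ccc(OCc4ccccc4)cc3)cc(=O)c2c(OCc2ccccc2)c1-c1c(O)c(C(=O)C#Cc2ccc(OCc3ccccc3)cc2)c(O[Si](C(C)C)(C(C)C)C(C)C)cc1O[Si](C(C)C)(C(C)C)C(C)C | intermediate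
29 | 5-(benzyloxy)-2-[4-(benzyloxy)phenyl]-6-{3-[3-(4-benzyloxyphenyl)-3-(diethylamino)prop-2-enoyl]-2-hydroxy-4,6-bis(triisopropylsilyloxy)phenyl}-7-methoxy-4H-chromen-4-one (mixture of double-bond isomers) | COc1cc2oc(-c3ccc(OCc4ccccc4)cc3)cc(=O)c2c(OCc2ccccc2)c1-c1c(O)c(C(=O)C=C(N(CC)CC)c2ccc(OCc3ccccc3)cc2)c(O[Si](C(C)C)(C(C)C)C(C)C)cc1O[Si](C(C)C)(C(C)C)C(C)C | intermediate
30 | 5,4',4'''-tri-O-benzyl-7-O-methyl-5'',7''-bis-O-(triisopropylsilyl)-6,8''-biapigenin | COc1cc2oc(-c3ccc(OCc4ccccc4)cc3)cc(=O)c2c(OCc2ccccc2)c1-c1c(O[Si](C(C)C)(C(C)C)C(C)C)cc(O[Si](C(C)C)(C(C)C)C(C)C)c2c(=O)cc(-c3ccc(OCc4ccccc4)cc3)oc12 | intermediate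
31 | 5,4',4'''-tri-O-benzyl-7-O-methyl-6,8''-biapigenin | COc1cc2oc(-c3ccc(OCc4ccccc4)cc3)cc(=O)c2c(OCc2ccccc2)c1-c1c(O)cc(O)c2c(=O)cc(-c3ccc(OCc4ccccc4)cc3)oc12 | intermediate
32 | 7-O-methyl-6,8''-biapigenin (CNP0246647.0) | COc1cc2oc(-c3ccc(O)cc3)cc(=O)c2c(O)c1-c1c(O)cc(O)c2c(=O)cc(-c3ccc(O)cc3)oc12 | target

## Step count and least certain steps

Total: 15 steps. Longest linear sequence: 13 steps (steps 1–5 and 8–15 from 1). The siloxyalkyne branch (steps 6 and 7) joins at step 8.

**Step 9 (key step).** The vinylketene 18 forms reversibly and carries a bulky aryl group on its terminus, so capture by 14 may be slow. Ketene oligomerisation, a thermal silyl shift of 14 to a silylketene, or migration of the enol ether double bond of 17 toward the aryl-bearing carbon could then take over; the last would end in a phenol para to the aryl group. The fallback gives up the pericyclic ring construction and makes the biaryl bond by Suzuki–Miyaura coupling. It sets out from iodide 6 and comes back at 22. Phloroglucinol is silylated twice (i-Pr3SiCl, imidazole, DMF) to 3,5-bis(triisopropylsilyloxy)phenol F1. This is protected with MeOCH2Cl and i-Pr2NEt as 1-(methoxymethoxy)-3,5-bis(triisopropylsilyloxy)benzene F2. Ortho-lithiation next to the acetal oxygen (n-BuLi, TMEDA) and trapping with 2-isopropoxy-4,4,5,5-tetramethyl-1,3,2-dioxaborolane give the pinacol boronate F3. Coupling of F3 with 6 (Pd(OAc)2, SPhos, K3PO4, toluene/H2O, 100 °C) gives the methoxymethyl ether of 22, F4. Removal of the acetal with ZnBr2 and n-PrSH in CH2Cl2 gives 22.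

**Step 7.** Cleavage of the O–Si bond or addition of methanol could compete with the wanted C–Si cleavage, so that 14 is not obtained pure. The fallback does not make 14; it carries the Me3Si group through both cycloadditions. It sets out from 13 and comes back at 22. Ketene 16, generated as in step 8, is trapped by 13 to give 4-(Ar1)-3-(triisopropylsilyloxy)-2-(trimethylsilyl)cyclobut-2-en-1-one F5. Its vinyl C–Si bond sits on the nucleophilic carbon of the enol ether and is cleaved by ipso-protonation (CF3CO2H, 1 equiv, CH2Cl2, −20 °C) to give 17. Heating 17 with 13 as in step 9 gives 5-(benzyloxy)-2-[4-(benzyloxy)phenyl]-6-[2-hydroxy-4,6-bis(triisopropylsilyloxy)-3-(trimethylsilyl)phenyl]-7-methoxy-4H-chromen-4-one F6. Protodesilylation of this electron-rich arylsilane (CF3CO2H, CH2Cl2, 0 °C) gives 22.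

**Step 8.** Dimerisation of the arylketene, or acylation of 14 by 15 before dehydrochlorination, could consume the material, and the ammonium salt may degrade 14. The fallback generates the same ketene without acid chloride or amine, by retro-ene fragmentation of an alkynyl ether. It sets out from 6 and comes back at 22, with 17 formed and consumed in the same flask. Negishi coupling of 6 with (ethoxyethynyl)zinc chloride (from ethoxyacetylene, n-BuLi and ZnCl2; Pd(PPh3)4, THF) gives 5-(benzyloxy)-2-[4-(benzyloxy)phenyl]-6-(ethoxyethynyl)-7-methoxy-4H-chromen-4-one F7. Heating F7 with 14 (4 equiv) in toluene at 110 °C expels ethene, releases 16, and lets the [2+2] step and the benzannulation run on to 22.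

**Step 10.** The magnesium phenoxide is shielded by the flanking aryl group and a silyl ether, so formaldehyde delivery may fail. Chelation could also detach the 5-O-benzyl group; that would not harm the endgame, since O5 is free in 32. The fallback brings C4'' in with the alkyne of the key step. It sets out from 17 and comes back at 24. 3,3-Diethoxyprop-1-yne is converted by the method of step 6 (n-BuLi; LiOOt-Bu; i-Pr3SiOTf) into [(3,3-diethoxyprop-1-yn-1-yl)oxy]triisopropylsilane F8. Heating 17 with F8 as in step 9 gives 5-(benzyloxy)-2-[4-(benzyloxy)phenyl]-6-[3-(diethoxymethyl)-2-hydroxy-4,6-bis(triisopropylsilyloxy)phenyl]-7-methoxy-4H-chromen-4-one F9. Mild acetal hydrolysis (pyridinium p-toluenesulfonate, acetone/H2O) gives 24.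

**Step 4.** Oxidative addition and transmetalation at the di-ortho-substituted iodide may be slow, so that protodeiodination wins. The fallback couples the smallest possible carbon partner and adjusts the oxidation state afterwards. It sets out from 6 and comes back at 9. Suzuki–Miyaura vinylation (potassium vinyltrifluoroborate, PdCl2(dppf), Cs2CO3, THF/H2O, 80 °C) gives 5-(benzyloxy)-2-[4-(benzyloxy)phenyl]-6-ethenyl-7-methoxy-4H-chromen-4-one F10. Hydroboration with 9-BBN and oxidation with NaBO3 give 5-(benzyloxy)-2-[4-(benzyloxy)phenyl]-6-(2-hydroxyethyl)-7-methoxy-4H-chromen-4-one F11. Oxidation with TEMPO and PhI(OAc)2 in MeCN/H2O gives acid 9.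

**Step 2.** Iodination could occur at C8 or twice, giving the wrong regiochemistry. The fallback fixes C6 by a sigmatropic shift and avoids both the iodide and the cross-coupling. It sets out from 4 and comes back at 9.
- O-Allylation of 4 (allyl bromide, K2CO3, DMF) gives 5-(allyloxy)-2-[4-(benzyloxy)phenyl]-7-methoxy-4H-chromen-4-one F12.
- Claisen rearrangement (N,N-diethylaniline, 200 °C) can only deliver the allyl group to the free ortho carbon C6 and gives 6-allyl-2-[4-(benzyloxy)phenyl]-5-hydroxy-7-methoxy-4H-chromen-4-one F13.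
- Benzylation as in step 3 gives 6-allyl-5-(benzyloxy)-2-[4-(benzyloxy)phenyl]-7-methoxy-4H-chromen-4-one F14.
- Lemieux–Johnson cleavage (OsO4 cat., NaIO4, 2,6-lutidine, dioxane/H2O) gives 2-(Ar1)acetaldehyde F15.
- Pinnick oxidation (NaClO2, NaH2PO4, 2-methylbut-2-ene) gives acid 9.

## Further compounds

F1 | step 9 | 3,5-bis(triisopropylsilyloxy)phenol | Oc1cc(O[Si](C(C)C)(C(C)C)C(C)C)cc(O[Si](C(C)C)(C(C)C)C(C)C)c1
F2 | step 9 | 1-(methoxymethoxy)-3,5-bis(triisopropylsilyloxy)benzene | COCOc1cc(O[Si](C(C)C)(C(C)C)C(C)C)cc(O[Si](C(C)C)(C(C)C)C(C)C)c1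
F3 | step 9 | 2-[2-(methoxymethoxy)-4,6-bis(triisopropylsilyloxy)phenyl]-4,4,5,5-tetramethyl-1,3,2-dioxaborolane | COCOc1cc(O[Si](C(C)C)(C(C)C)C(C)C)cc(O[Si](C(C)C)(C(C)C)C(C)C)c1B1OC(C)(C)C(C)(C)O1
F4 | step 9 | 5-(benzyloxy)-2-[4-(benzyloxy)phenyl]-7-methoxy-6-[2-(methoxymethoxy)-4,6-bis(triisopropylsilyloxy)phenyl]-4H-chromen-4-one | COc1cc2oc(-c3ccc(OCc4ccccc4)cc3)cc(=O)c2c(OCc2ccccc2)c1-c1c(OCOC)cc(O[Si](C(C)C)(C(C)C)C(C)C)cc1O[Si](C(C)C)(C(C)C)C(C)C
F5 | step 7 | racemic 4-(Ar1)-3-(triisopropylsilyloxy)-2-(trimethylsilyl)cyclobut-2-en-1-one | COc1cc2oc(-c3ccc(OCc4ccccc4)cc3)cc(=O)c2c(OCc2ccccc2)c1C1C(=O)C([Si](C)(C)C)=C1O[Si](C(C)C)(C(C)C)C(C)C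
F6 | step 7 | 5-(benzyloxy)-2-[4-(benzyloxy)phenyl]-6-[2-hydroxy-4,6-bis(triisopropylsilyloxy)-3-(trimethylsilyl)phenyl]-7-methoxy-4H-chromen-4-one | COc1cc2oc(-c3ccc(OCc4ccccc4)cc3)cc(=O)c2c(OCc2ccccc2)c1-c1c(O)c([Si](C)(C)C)c(O[Si](C(C)C)(C(C)C)C(C)C)cc1O[Si](C(C)C)(C(C)C)C(C)C
F7 | step 8 | 5-(benzyloxy)-2-[4-(benzyloxy)phenyl]-6-(ethoxyethynyl)-7-methoxy-4H-chromen-4-one | COc1cc2oc(-c3ccc(OCc4ccccc4)cc3)cc(=O)c2c(OCc2ccccc2)c1C#COCC
F8 | step 10 | [(3,3-diethoxyprop-1-yn-1-yl)oxy]triisopropylsilane | CCOC(OCC)C#CO[Si](C(C)C)(C(C)C)C(C)C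
F9 | step 10 | 5-(benzyloxy)-2-[4-(benzyloxy)phenyl]-6-[3-(diethoxymethyl)-2-hydroxy-4,6-bis(triisopropylsilyloxy)phenyl]-7-methoxy-4H-chromen-4-one | COc1cc2oc(-c3ccc(OCc4ccccc4)cc3)cc(=O)c2c(OCc2ccccc2)c1-c1c(O)c(C(OCC)OCC)c(O[Si](C(C)C)(C(C)C)C(C)C)cc1O[Si](C(C)C)(C(C)C)C(C)C
F10 | step 4 | 5-(benzyloxy)-2-[4-(benzyloxy)phenyl]-6-ethenyl-7-methoxy-4H-chromen-4-one | COc1cc2oc(-c3ccc(OCc4ccccc4)cc3)cc(=O)c2c(OCc2ccccc2)c1C=C
F11 | step 4 | 5-(benzyloxy)-2-[4-(benzyloxy)phenyl]-6-(2-hydroxyethyl)-7-methoxy-4H-chromen-4-one | COc1cc2oc(-c3ccc(OCc4ccccc4)cc3)cc(=O)c2c(OCc2ccccc2)c1CCO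
F12 | step 2 | 5-(allyloxy)-2-[4-(benzyloxy)phenyl]-7-methoxy-4H-chromen-4-one | COc1cc2oc(-c3ccc(OCc4ccccc4)cc3)cc(=O)c2c(OCC=C)c1
F13 | step 2 | 6-allyl-2-[4-(benzyloxy)phenyl]-5-hydroxy-7-methoxy-4H-chromen-4-one | COc1cc2oc(-c3ccc(OCc4ccccc4)cc3)cc(=O)c2c(O)c1CC=C
F14 | step 2 | 6-allyl-5-(benzyloxy)-2-[4-(benzyloxy)phenyl]-7-methoxy-4H-chromen-4-one | COc1cc2oc(-c3ccc(OCc4ccccc4)cc3)cc(=O)c2c(OCc2ccccc2)c1CC=C
F15 | step 2 | 2-{5-(benzyloxy)-2-[4-(benzyloxy)phenyl]-7-methoxy-4-oxo-4H-chromen-6-yl}acetaldehyde | COc1cc2oc(-c3ccc(OCc4ccccc4)cc3)cc(=O)c2c(OCc2ccccc2)c1CC=O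
A1 | alternative 1 | 2',4',6'-trihydroxy-3'-(tri-O-benzylapigenin-8''-yl)-4-benzyloxychalcone | O=C(/C=C/c1ccc(OCc2ccccc2)cc1)c1c(O)cc(O)c(-c2c(OCc3ccccc3)cc(OCc3ccccc3)c3c(=O)cc(-c4ccc(OCc5ccccc5)cc4)oc23)c1O
A2 | alternative 1 | 6-[(E)-4-(4-benzyloxyphenyl)-2-oxobut-3-en-1-yl]-4-hydroxy-3-(tri-O-benzylapigenin-8-yl)-2H-pyran-2-one | O=C(/C=C/c1ccc(OCc2ccccc2)cc1)CC1=CC(O)=C(c2c(OCc3ccccc3)cc(OCc3ccccc3)c3c(=O)cc(-c4ccc(OCc5ccccc5)cc4)oc23)C(=O)O1
A3 | alternative 2 | 5-O-methyl-5'',7'',4',4'''-tetra-O-benzyl derivative of the target | COc1cc2oc(-c3ccc(OCc4ccccc4)cc3)cc(=O)c2c(OC)c1-c1c(OCc2ccccc2)cc(OCc2ccccc2)c2c(=O)cc(-c3ccc(OCc4ccccc4)cc3)oc12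
A4 | alternative 2 | biaryl bis(acylphosphorane) bis(4-benzyloxybenzoate) | COc1cc(OC(=O)c2ccc(OCc3ccccc3)cc2)c(C(=O)C=P(c2ccccc2)(c2ccccc2)c2ccccc2)c(OC)c1-c1c(OCc2ccccc2)cc(OCc2ccccc2)c(C(=O)C=P(c2ccccc2)(c2ccccc2)c2ccccc2)c1OC(=O)c1ccc(OCc2ccccc2)cc1
A5 | alternative 3 | 5'',7'',4',4'''-tetra-O-benzyl-6,8''-biapigenin with free 5-OH and 7-OH | Oc1cc2oc(-c3ccc(OCc4ccccc4)cc3)cc(=O)c2c(O)c1-c1c(OCc2ccccc2)cc(OCc2ccccc2)c2c(=O)cc(-c3ccc(OCc4ccccc4)cc3)oc12
A6 | alternative 3 | methyl 6-[4-(benzyloxy)phenyl]-2-methyl-4-oxo-4H-pyran-3-carboxylate | COC(=O)c1c(C)oc(-c2ccc(OCc3ccccc3)cc2)cc1=O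
A7 | alternative 3 | 2-{5,7-bis(benzyloxy)-2-[4-(benzyloxy)phenyl]-4-oxo-4H-chromen-8-yl}acetyl chloride | O=C(Cl)Cc1c(OCc2ccccc2)cc(OCc2ccccc2)c2c(=O)cc(-c3ccc(OCc4ccccc4)cc3)oc12
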